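## The problem

The target (16) is a germacrane: a ten-membered carbocycle C1–C10 in which one oxygen bridges C3 and C10, so that C10–C1(=O)–C2=C3–O forms a 3(2H)-furanone. A trans-fused α-methyl-γ-lactone (C11, C12) sits on C6/C7, and C8 carries a tigloyloxy group. Six stereocentres must be right, (4S,6R,7S,8S,10R,11S). C6, C7, C8 and C11 are contiguous and can steer one another; C4 and C10 lie across the ring and feel the others only through the conformation of the medium ring. Direct closure of a ten-membered ring is slow and invites transannular side reactions. Several groups are fragile: the furanone is a vinylogous ester whose C4–H is vinylogously acidic, C11 is epimerisable, the tiglate is reducible and light-sensitive, and a 1(10)-olefin beside a C3 ketone moves into conjugation with base. The enabling feature is that C5 and C10 face each other across the ring. A bond between them gives the eudesmanolide decalin (ring A = C1–C5, C10; ring B = C5–C10), and all fifteen carbons, the C3 oxygen and the C6, C7 and C11 centres then coincide with α-santonin (1). The oxidised carbons C1–C3 of the furanone mark a cyclohexa-1,3-diene (C1=C2, C3=C4) flanking that C5–C10 bond, which can therefore be cleaved electrocyclically. Santonin lacks only the C8 oxygen, which its congener artemisin (2) carries in the required 8α configuration.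

## Retrosynthesis

**C8 ester.** The C8–O acyl bond is cut first, giving alcohol 13 and tiglic acid (14). The tiglate would not survive the copper hydride, the osmylation or the 254 nm light used earlier, so it must come last. The forward step has to acylate a hindered secondary alcohol without epimerising C4 or C11 and without letting the lactone migrate to the free C8 hydroxyl.

**Furanone.** After the silyl ether is put back (12), the C3–O enol ether bond of the furanone is cut, not the C10–O bond. This leads to the α′-hydroxy-1,3-diketone 11 and, one oxidation level down, the 1,10-diol 10. Cutting at C10 instead would make C10 the electrophilic carbon of an epoxide opening and leave its configuration to the mechanism. With the chosen cut the C10–O bond is made early by syn addition and never broken. The forward reaction is the classical acid cyclodehydration of a hydroxy diketone.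

**Diol.** Both C–O bonds at C1 and C10 are removed, giving the E-olefin of ketone 9. The forward step must add both oxygens to the face of the 1(10)-olefin that gives (10R); the C1 carbinol configuration is irrelevant because C1 becomes a ketone.

**C4–C5 saturation.** Restoring the C4=C5 bond gives dienone 8. The reduction is placed here, not after furanone formation: a furanone carrying an E-4,5-olefin would be strained, and a 4-ene invites transannular attack during oxidation at C1/C10. The forward step must reduce only the conjugated olefin. C4 is left for thermodynamic control in the bicyclic furanone.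

**Ketone unmasking.** Ketone 8 is the hydrolysis product of silyl dienol ether 7, in which C1=C10, C2=C3 and C4=C5 form a triene.

**Key disconnection.** Joining C5 to C10 in 7 gives the trans-fused eudesma-1,3-diene 6. Cuts at other ring bonds (C7–C8, C2–C3) give open chains that need a medium-ring cyclisation and a de novo build of every stereocentre. This cut gives a decalin with four stereocentres already in place and asks only for a selective photochemical opening.

**Diene from the pool.** Diene 6 comes from enone 5 by enolisation towards C4, the only direction open because C10 is quaternary. Enone 5 comes from saturated ketone 3 by dehydrogenation at C1–C2, and 3 from artemisin (2) by hydrogenation. Artemisin is reached from α-santonin (1) by hydroxylation of the equatorial C8–H bond.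

## Roads not taken

**Alternative 1:** The cut is at C7–C8. In the forward step SmI2 (divalent samarium) would reduce the aldehyde of seco aldehyde A2 to a ketyl that adds to C7 of its butenolide, and the samarium enolate would be protonated at C11, giving hydroxy lactone A1 (the same compound as 13).
- Merits: it is convergent, makes C7, C8 and C11 in one operation, needs no photochemistry, and ends one step from the target. In end-game length it beats the chosen plan.
- Weak points: three stereocentres come from one medium-ring transition state with only remote control. The furanone in A2 is at risk, since its carbonyl is an α-alkoxy ketone (C10–O) of the kind SmI2 cleaves. A2 must be assembled with C4, C6 and C10 set without help from a terpene.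
- Comparison: the chosen plan takes C6, C7 and C11 from santonin and C8 from an oxidation with retention, and closes no medium ring. Against the convergence of A1 it offers secure stereocentres and a shorter path to the ring.

**Alternative 2:** The cuts are at C2–C3 and C1–O. Oxidation of aldoxime A4 with NaOCl would give a nitrile oxide that adds across the vinyl group on the C10 carbinol, closing the isoxazoline and the carbocycle in A3.
- Merits: nitrile oxide cycloadditions do close medium rings, the regiochemistry is reliable, and the isoxazoline is a masked C1 carbinol/C3 ketone, so it feeds the same hydroxy diketone end-game used here. The C10 carbinol is set before ring closure, which is firmer than the facial selectivity the chosen plan needs at C10.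
- Weak points: A4 carries all six stereocentres on an open chain and needs a long linear build. The closure is a ten-membered cyclisation at high dilution, and N–O cleavage adds a step.
- Comparison: the two plans share the end-game. The chosen one reaches the ring in far fewer steps, but is less secure at C10.

**Alternative 3:** The cut is the C10–O bond at the dihydrofuranol level. Acid would let the C3 carbonyl oxygen of epoxy ketone A6 open the epoxide at C10 and, after loss of a C2 proton, give A5, which is one oxidation from the target.
- Merits: it is biomimetic, keeps the tiglate on, needs no protecting group, and is about one step shorter than the end-game chosen here.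
- Weak points: the opening is a 5-endo attack at a tertiary epoxide carbon. The furanone oxygen of the target sits at C10 where a peripheral oxidant would place its oxygen, so an invertive opening needs the (1S,10S)-epoxide A6, formed on the face that the usual crown conformer hides. The accessible (1R,10R)-epoxide would need an opening with retention. Hydride shift, allylic alcohol formation and β-elimination at C1–O compete. A6 is itself a 3-oxogermacr-1(10)-ene, so this alternative is an end-game and leaves the ten-membered ring unsolved.
- Comparison: the chosen plan pays one extra oxidation step and attaches the tiglate last, in exchange for a C10–O bond that is made once and kept.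

Key step: step 5

## Route

Remarks on the chemistry:
- α and β are used as in eudesmane drawings (the C10 methyl of 1 is β; H7 and the C6–O bond are α). Germacrane numbering is kept after ring opening.
- C4 of 9–11 forms without control. The (4S) epimer is drawn and its epimer travels with it until the equilibration in step 9.

Step 1
Reactants: 1 α-santonin
Product: 2 artemisin (8α-hydroxy-α-santonin)
Conditions: Absidia coerulea (growing culture), glucose–peptone medium, air, 27 °C, 5 d
Reagents that add atoms: dioxygen, O=O
Why: Whole-cell cytochrome P450 hydroxylation of an unactivated methylene, a documented biotransformation of santonin by Mucorales fungi (C8 and C11 are the usual sites). Oxygen replaces the equatorial 8α hydrogen with retention, so C8 (S) is set by the enzyme; the 11-hydroxy isomer is removed by chromatography.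

Step 2
Reactants: 2 artemisin
Product: 3 8α-hydroxy-3-oxo-4α-methyl-5αH-eudesman-6α,12-olide
Conditions: H2 (1 atm), 10% Pd/C, EtOAc, rt; then HCl (cat.), CHCl3, rt
Reagents that add atoms: none
Why: Heterogeneous hydrogenation of the cross-conjugated dienone, as practised on santonin. Hydrogen adds from the α face, opposite the axial C10 methyl, which sets 5α-H (trans-decalin); the acid treatment equilibrates C4 through the enol to the equatorial 4α-methyl ketone.

Step 3
Reactants: 3 8α-hydroxy-3-oxo-4α-methyl-5αH-eudesman-6α,12-olide
Product: 5 8α-hydroxy-3-oxo-4α-methyl-5αH-eudesm-1-en-6α,12-olide, via 2α-phenylselanyl ketone 4 (not isolated)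
Conditions: PhSeCl, EtOAc, rt; then 30% H2O2, pyridine, CH2Cl2, 0 °C to rt
Reagents that add atoms: none
Why: Acid-catalysed α-selenenylation of the ketone followed by selenoxide syn-elimination. A trans-fused 3-ketone enolises towards C2, so selenium enters at C2 and elimination gives the 1-en-3-one with C4 untouched.

Step 4
Reactants: 5 8α-hydroxy-3-oxo-4α-methyl-5αH-eudesm-1-en-6α,12-olide
Product: 6 3,8α-bis(tert-butyldimethylsilyloxy)-5αH-eudesma-1,3-dien-6α,12-olide
Conditions: TBSOTf (3 equiv), Et3N, CH2Cl2, −78 to 0 °C
Reagents that add atoms: tert-butyldimethylsilyl trifluoromethanesulfonate (TBSOTf), CC(C)(C)[Si](C)(C)OS(=O)(=O)C(F)(F)F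
Why: Soft enolisation with silyl triflate and amine. C10 is quaternary, so the enone can enolise only towards C4 (axial H4β) and the C1=C2/C3=C4 diene is the sole dienol ether; the same reagent silylates the C8 alcohol.

Step 5
Reactants: 6 3,8α-bis(tert-butyldimethylsilyloxy)-5αH-eudesma-1,3-dien-6α,12-olide
Product: 7 3,8α-bis(tert-butyldimethylsilyloxy)germacra-1(10),2,4-trien-6α,12-olide (C1=C10 and C4=C5 trans, C2=C3 cis in the ring)
Conditions: hν (254 nm, low-pressure Hg lamp, quartz), degassed pentane, −78 °C, about half conversion
Reagents that add atoms: none
Why: Excitation of the s-cis diene (C1=C2–C3=C4, held cisoid in ring A) is followed by a six-electron electrocyclic opening that breaks the C5–C10 σ bond in the conrotatory sense required of the excited state. The closest known reaction type is the photochemical opening of ring-fused cyclohexa-1,3-dienes to Z-hexatrienes, as in provitamin D to previtamin D and trans-fused eudesma-1,3-dienes to germacra-1(10),2,4-trienes. No ring is closed: the ten-membered ring appears because the bond shared by rings A and B is excised, so no medium-ring cyclisation is needed. No stereocentre is created; C5 and C10 become trigonal, and the two new olefin geometries follow from the trans ring fusion, whose equatorial ring-B bonds (C5–C6, C10–C9) turn outward under conrotation while axial H5 and the C10 methyl turn inward, giving E olefins at C1=C10 and C4=C5 around the ring-cis enol ether. The step needs chemoselectivity for the diene, which is secured because the lactone and both silyl ethers are transparent at 254 nm. It also has to be stopped, since the opening is photoreversible and the triene absorbs too; hence cold, dilute irradiation to partial conversion with 6 recovered and recycled. Low temperature also suppresses thermal disrotatory reclosure of 7 to a cis-fused diene, so 7 is kept cold in solution and taken directly into step 6.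

Step 6
Reactants: 7 3,8α-bis(tert-butyldimethylsilyloxy)germacra-1(10),2,4-trien-6α,12-olide
Product: 8 8α-(tert-butyldimethylsilyloxy)-3-oxogermacra-1(10)E,4E-dien-6α,12-olide
Conditions: TBAF (1.05 equiv), AcOH, THF, −78 to −30 °C
Reagents that add atoms: none
Why: Fluoride cleaves the silyl dienol ether much faster than the secondary alkyl silyl ether, and the buffered dienolate is protonated kinetically at C2 (α-protonation of a dienolate), giving the ketone with the 1(10)-E olefin intact. Removing the C2=C3 bond also ends the risk of thermal reclosure.

Step 7
Reactants: 8 8α-(tert-butyldimethylsilyloxy)-3-oxogermacra-1(10)E,4E-dien-6α,12-olide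
Product: 9 8α-(tert-butyldimethylsilyloxy)-3-oxogermacr-1(10)E-en-6α,12-olide (4S epimer drawn)
Conditions: [(Ph3P)CuH]6 (Stryker's reagent), H2O (2 equiv), benzene, rt
Reagents that add atoms: none
Why: Conjugate reduction of an enone by copper hydride. Hydride adds to C5 of the only conjugated olefin and leaves the isolated C1=C10 bond, the lactone and the silyl ether alone. C4 arises by protonation of the copper enolate and is not controlled here; both epimers are carried on because C4 is equilibrated in step 9.

Step 8
Reactants: 9 8α-(tert-butyldimethylsilyloxy)-3-oxogermacr-1(10)E-en-6α,12-olide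
Product: 10 (1R,10R)-1,10-dihydroxy-8α-(tert-butyldimethylsilyloxy)-3-oxogermacran-6α,12-olide (in equilibrium with its 3,10-hemiketal)
Conditions: OsO4 (2 mol%), (DHQD)2PHAL (5 mol%), NMO, acetone/H2O, 0 °C
Reagents that add atoms: N-methylmorpholine N-oxide, C[N+]1([O-])CCOCC1; water, O (the two hydroxyl oxygens are passed on through OsO4)
Why: Ligand-accelerated catalytic osmylation (Sharpless-type dihydroxylation with NMO as reoxidant, chosen because it is not basic and so spares the β,γ-unsaturated ketone). Syn addition to the peripheral face of the E-olefin in the crown-type conformer (C10 methyl on the β face) gives the (1R,10R)-diol, and the DHQD ligand favours the same face by the Sharpless mnemonic (olefinic H south-east, C9 south-west, C10 methyl north-west). The C10–O bond made here becomes the furanone C–O bond unchanged.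

Step 9
Reactants: 10 (1R,10R)-1,10-dihydroxy-8α-(tert-butyldimethylsilyloxy)-3-oxogermacran-6α,12-olide
Product: 12 (4S,10R)-8α-(tert-butyldimethylsilyloxy)-1-oxo-3,10-epoxygermacr-2-en-6α,12-olide, via 10-hydroxy-1,3-diketone 11 (not isolated)
Conditions: Dess–Martin periodinane, CH2Cl2, 0 °C to rt; then p-TsOH·H2O (cat.), rt; then DBU (cat.), toluene, 40 °C
Reagents that add atoms: none
Why: Dess–Martin oxidation of the secondary C1 alcohol gives the α′-hydroxy-1,3-diketone, which under acid closes through its 3,10-hemiketal (5-exo-trig addition of the C10 hydroxyl to the C3 carbonyl) and loses water to the 3(2H)-furanone, the classical cyclodehydration. C10 is not touched. DBU then equilibrates C4 through the extended enolate; the 4S epimer is expected to prevail because its methyl lies on the convex face, anti to the C5–C9 bridge, with H4 in the plane of the enol ether.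

Step 10
Reactants: 12 (4S,10R)-8α-(tert-butyldimethylsilyloxy)-1-oxo-3,10-epoxygermacr-2-en-6α,12-olide
Product: 13 (4S,10R)-8α-hydroxy-1-oxo-3,10-epoxygermacr-2-en-6α,12-olide
Conditions: HF·pyridine, THF, 0 °C to rt
Reagents that add atoms: none
Why: Fluoride cleavage of the secondary silyl ether under mildly acidic, non-aqueous conditions, which spare the furanone and the epimerisable C4 and C11 centres and give lactone migration to the C8 hydroxyl no base to work with.

Step 11
Reactants: 13 (4S,10R)-8α-hydroxy-1-oxo-3,10-epoxygermacr-2-en-6α,12-olide; 14 tiglic acid
Product: 16 (4S,6R,7S,8S,10R,11S)-8α-tigloyloxy-1-oxo-3,10-epoxygermacr-2-en-6α,12-olide (target), via tiglic 2,4,6-trichlorobenzoic anhydride 15 (not isolated)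
Conditions: 2,4,6-Cl3C6H2COCl, Et3N, THF, rt; then 13, DMAP, toluene, rt
Reagents that add atoms: none
Why: Yamaguchi esterification. The mixed anhydride acylates the hindered equatorial C8 alcohol under DMAP catalysis with retention at C8; tiglic acid is the stable E isomer and does not isomerise.

## Compound list

1 | α-santonin | C[C@H]1[C@@H]2CC[C@]3(C=CC(=O)C(=C3[C@H]2OC1=O)C)C | starting material
2 | artemisin (8α-hydroxy-α-santonin) | C[C@H]1[C@@H]2[C@@H](O)C[C@]3(C=CC(=O)C(=C3[C@H]2OC1=O)C)C | intermediate
3 | 8α-hydroxy-3-oxo-4α-methyl-5αH-eudesman-6α,12-olide (11S) | C[C@H]1[C@@H]2[C@@H](O)C[C@]3(CCC(=O)[C@@H](C)[C@@H]3[C@H]2OC1=O)C | intermediate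
4 | 2α-phenylselanyl derivative of 3 | C[C@H]1[C@@H]2[C@@H](O)C[C@]3(C[C@@H]([Se]c4ccccc4)C(=O)[C@@H](C)[C@@H]3[C@H]2OC1=O)C | intermediate (not isolated)
5 | 8α-hydroxy-3-oxo-4α-methyl-5αH-eudesm-1-en-6α,12-olide | C[C@H]1[C@@H]2[C@@H](O)C[C@]3(C=CC(=O)[C@@H](C)[C@@H]3[C@H]2OC1=O)C | intermediate
6 | 3,8α-bis(tert-butyldimethylsilyloxy)-5αH-eudesma-1,3-dien-6α,12-olide | C[C@H]1[C@@H]2[C@@H](O[Si](C)(C)C(C)(C)C)C[C@]3(C=CC(O[Si](C)(C)C(C)(C)C)=C(C)[C@@H]3[C@H]2OC1=O)C | intermediate (key-step precursor)
7 | 3,8α-bis(tert-butyldimethylsilyloxy)germacra-1(10),2,4-trien-6α,12-olide (C1=C10 and C4=C5 trans, C2=C3 cis in the ring) | C[C@H]1[C@@H]2[C@@H](O[Si](C)(C)C(C)(C)C)C/C(C)=C/C=C(O[Si](C)(C)C(C)(C)C)\C(C)=C\[C@H]2OC1=O | intermediate (key-step product)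
8 | 8α-(tert-butyldimethylsilyloxy)-3-oxogermacra-1(10)E,4E-dien-6α,12-olide | C[C@H]1[C@@H]2[C@@H](O[Si](C)(C)C(C)(C)C)C/C(C)=C/CC(=O)/C(C)=C/[C@H]2OC1=O | intermediate
9 | 8α-(tert-butyldimethylsilyloxy)-3-oxogermacr-1(10)E-en-6α,12-olide (4S epimer drawn; formed with its 4R epimer) | C[C@H]1[C@@H]2[C@@H](O[Si](C)(C)C(C)(C)C)C/C(C)=C/CC(=O)[C@@H](C)C[C@H]2OC1=O | intermediate
10 | (1R,10R)-1,10-dihydroxy-8α-(tert-butyldimethylsilyloxy)-3-oxogermacran-6α,12-olide (4S drawn; open form of the 3,10-hemiketal) | C[C@H]1[C@@H]2[C@@H](O[Si](C)(C)C(C)(C)C)C[C@@](C)(O)[C@H](O)CC(=O)[C@@H](C)C[C@H]2OC1=O | intermediate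
11 | (10R)-10-hydroxy-8α-(tert-butyldimethylsilyloxy)-1,3-dioxogermacran-6α,12-olide (4S drawn) | C[C@H]1[C@@H]2[C@@H](O[Si](C)(C)C(C)(C)C)C[C@@](C)(O)C(=O)CC(=O)[C@@H](C)C[C@H]2OC1=O | intermediate (not isolated)
12 | (4S,10R)-8α-(tert-butyldimethylsilyloxy)-1-oxo-3,10-epoxygermacr-2-en-6α,12-olide | C[C@H]1[C@@H]2[C@@H](O[Si](C)(C)C(C)(C)C)C[C@@]3(C)OC(=CC3=O)[C@@H](C)C[C@H]2OC1=O | intermediate
13 | (4S,10R)-8α-hydroxy-1-oxo-3,10-epoxygermacr-2-en-6α,12-olide | C[C@H]1[C@@H]2[C@@H](O)C[C@@]3(C)OC(=CC3=O)[C@@H](C)C[C@H]2OC1=O | intermediate
14 | tiglic acid ((E)-2-methylbut-2-enoic acid) | C/C=C(\C)C(=O)O | starting material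
15 | tiglic 2,4,6-trichlorobenzoic anhydride | C/C=C(\C)C(=O)OC(=O)c1c(Cl)cc(Cl)cc1Cl | intermediate (not isolated)
16 | CNP0235937.1, (4S,6R,7S,8S,10R,11S)-8α-tigloyloxy-1-oxo-3,10-epoxygermacr-2-en-6α,12-olide | C/C=C(\C)C(=O)O[C@H]1C[C@@]2(C)OC(=CC2=O)[C@@H](C)C[C@H]2OC(=O)[C@@H](C)[C@H]12 | target

## Step count and least certain steps

Total: 11 steps. Longest linear sequence: 11 steps (1 to 16); tiglic acid (14) enters in the last step.

**Step 5 (key step).** The opening may not stop cleanly at 7. The triene absorbs at the same wavelength and can be driven back to 6 or on to secondary photoproducts, it can reclose thermally to a cis-fused diene on warming, and the dienol silyl ether can be lost by adventitious protonolysis before the triene is intercepted. The fallback changes the enol derivative and the interception. It sets out from 5: the C8 alcohol alone is silylated (TBSCl, imidazole, DMF) to the enone silyl ether F1. Its lithium dienolate (LiN(SiMe3)2, THF, −78 °C) is O-acetylated with Ac2O to the 3-acetoxy-1,3-diene F2, the enol ester class that is the classical substrate for this opening in eudesmanolides. Irradiation as in step 5 should give the triene enol acetate F3, which tolerates cold chromatography. Cold methanolysis (K2CO3, MeOH, −20 °C, AcOH quench) then releases the ketone and the route is rejoined at 8.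

**Step 1.** Site selectivity of the enzymatic oxidation may be poor (C11 and ring A compete with C8) and the organism may reduce the C1=C2 bond, so little 2 would be obtained. The fallback takes 2 from nature: artemisin occurs beside santonin in Artemisia maritima and related species and is also offered as a natural-product reference substance. This fallback sets out from no compound of the route, leaves 1 aside, enters at 2 and makes no new compound (F0).

**Step 8.** Facial selectivity may be lost. Ketone 9 is a flexible 4,5-dihydro ring carried as two C4 epimers, and conformers with the C10 methyl on the α face would be attacked from the other side and give the 10-epi diol; the bulky ligand may also slow osmylation of the hindered olefin. The fallback changes the order of events and sets out from 8. The dienone is a crown-type 1(10),4-diene with a better defined peripheral face, and its enone olefin is inert to OsO4, so osmylation under the step 8 conditions should give the dienone diol F4. Conjugate reduction of F4 with [(Ph3P)CuH]6 as in step 7 rejoins the route at 10.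

**Step 9.** The equilibration at C4 may be incomplete or may not favour the 4S epimer strongly enough, and prolonged base may damage the furanone by conjugate addition. The fallback settles C4 before the oxygen bridge is made and sets out from 9 as formed in step 7. Ketone 9 is separated by chromatography from the 4R ketone F5, and F5 is re-equilibrated at the ketone stage (DBU, toluene) and recycled. Pure 9 is taken through steps 8 and 9 with the DBU operation left out and a brief acid-only closure, and the route is rejoined at 12.

## Further compounds

F1 | step 5 | 8α-(tert-butyldimethylsilyloxy)-3-oxo-4α-methyl-5αH-eudesm-1-en-6α,12-olide | C[C@H]1[C@@H]2[C@@H](O[Si](C)(C)C(C)(C)C)C[C@]3(C=CC(=O)[C@@H](C)[C@@H]3[C@H]2OC1=O)C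
F2 | step 5 | 3-acetoxy-8α-(tert-butyldimethylsilyloxy)-5αH-eudesma-1,3-dien-6α,12-olide | C[C@H]1[C@@H]2[C@@H](O[Si](C)(C)C(C)(C)C)C[C@]3(C=CC(OC(C)=O)=C(C)[C@@H]3[C@H]2OC1=O)C
F3 | step 5 | 3-acetoxy-8α-(tert-butyldimethylsilyloxy)germacra-1(10),2,4-trien-6α,12-olide (C1=C10 and C4=C5 trans, C2=C3 cis in the ring) | C[C@H]1[C@@H]2[C@@H](O[Si](C)(C)C(C)(C)C)C/C(C)=C/C=C(OC(C)=O)\C(C)=C\[C@H]2OC1=O
F0 | step 1 | none | none
F4 | step 8 | (1R,10R)-1,10-dihydroxy-8α-(tert-butyldimethylsilyloxy)-3-oxogermacr-4E-en-6α,12-olide | C[C@H]1[C@@H]2[C@@H](O[Si](C)(C)C(C)(C)C)C[C@@](C)(O)[C@H](O)CC(=O)/C(C)=C/[C@H]2OC1=O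
F5 | step 9 | (4R)-8α-(tert-butyldimethylsilyloxy)-3-oxogermacr-1(10)E-en-6α,12-olide (4-epimer of 9) | C[C@H]1[C@@H]2[C@@H](O[Si](C)(C)C(C)(C)C)C/C(C)=C/CC(=O)[C@H](C)C[C@H]2OC1=O
A1 | alternative 1 | 8-hydroxy furanone lactone (target without the tigloyl group) | O[C@H]1C[C@@]2(C)OC(=CC2=O)[C@@H](C)C[C@H]2OC(=O)[C@@H](C)[C@H]12
A2 | alternative 1 | seco aldehyde: furanone with a C8 aldehyde and an α-methyl butenolide open at C7–C8 | O=CC[C@@]2(C)OC(=CC2=O)[C@@H](C)C[C@H]1OC(=O)C(C)=C1
A3 | alternative 2 | isoxazoline-bridged ten-membered carbocycle | C[C@@]1(O)C[C@H](O[Si](C)(C)C(C)(C)C)[C@H]2[C@H](C)C(=O)O[C@@H]2C[C@H](C)C2=NO[C@@H]1C2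
A4 | alternative 2 | open-chain C3 aldoxime with the vinyl carbinol at C10 | C[C@](O)(C=C)C[C@H](O[Si](C)(C)C(C)(C)C)[C@H]1[C@H](C)C(=O)O[C@@H]1C[C@H](C)C=NO
A5 | alternative 3 | 3,10-oxygen-bridged 1-hydroxy-2-ene lactone 8-tiglate | C/C=C(\C)C(=O)O[C@H]1C[C@@]2(C)OC(=C[C@@H]2O)[C@@H](C)C[C@H]3OC(=O)[C@@H](C)[C@H]13
A6 | alternative 3 | (1S,10S)-1,10-epoxy-3-oxogermacran-6α,12-olide 8-tiglate | C/C=C(\C)C(=O)O[C@H]1C[C@]2(C)O[C@H]2CC(=O)[C@@H](C)C[C@H]2OC(=O)[C@@H](C)[C@H]12
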